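## Retrosynthetic overview
1. The depside acid comes from its benzyl ester by hydrogenolysis. Cutting the aryl ester C–O bond gives the ring A acid (2,4-dimethoxy-6-propylbenzoic acid) and the ring B phenol (benzyl 2,4-dihydroxy-6-propylbenzoate).
2. Both halves come from one intermediate, methyl 2,4-dihydroxy-6-propylbenzoate (methyl divarinate). Ring A needs double O-methylation and saponification; ring B needs saponification and benzylation of the carboxylate.
3. Methyl divarinate comes from methyl 2-hydroxy-4-oxo-6-propylcyclohex-2-ene-1-carboxylate by bromination–dehydrobromination.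
4. The key C–C bond is an intermolecular Michael addition of dimethyl malonate to (E)-hept-3-en-2-one, followed in the same pot by Dieckmann closure.
5. Ring order: one carbocycle is built (step 1) and aromatised (step 2). The batch is then split to serve as ring A and ring B, and no further ring is formed.

Assumption: the SMILES holds no stereocentre, stereogenic axis or double-bond geometry, so the target is achiral and no enantioselective step is needed. The racemic stereocentres of 3, 4 and 5 vanish on aromatisation.

## Route

Step 1
Reactants: 1 (E)-hept-3-en-2-one; 2 dimethyl malonate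
Product: 4 methyl 2-hydroxy-4-oxo-6-propylcyclohex-2-ene-1-carboxylate, via Michael adduct 3 (not isolated)
Conditions: NaOMe (1.2 equiv), MeOH, 0 °C → reflux, 3 h; then aq. HCl, 0 °C, pH 3
Reagents that add atoms: none
Why: The soft malonate anion adds 1,4 to the enone (Michael addition, the fragment-joining C–C bond), and the methyl-ketone enolate of 3 then closes the six-membered ring on one ester (Dieckmann-type intramolecular Claisen condensation), driven by the stabilised 1,3-dione enolate; the two new stereocentres are racemic and are erased in step 2.

Step 2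
Reactants: 4 methyl 2-hydroxy-4-oxo-6-propylcyclohex-2-ene-1-carboxylate
Product: 6 methyl 2,4-dihydroxy-6-propylbenzoate, via bromo dione 5 (not isolated)
Conditions: Br2 (1.0 equiv), DMF, 0 °C, 1 h → 80 °C, 12 h
Reagents that add atoms: none
Why: Electrophilic α-bromination of the enolised 1,3-dione gives 5, which on warming enolises and loses HBr by 1,4-elimination (bromination–dehydrobromination aromatisation), driven by the gain of aromaticity, while the ester survives as long as the bath stays at or below 80 °C.

Step 3 (about half of 6)
Reactants: 6 methyl 2,4-dihydroxy-6-propylbenzoate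
Product: 7 methyl 2,4-dimethoxy-6-propylbenzoate
Conditions: MeI (5 equiv), K2CO3 (4 equiv), DMF, rt → 40 °C, 24 h
Reagents that add atoms: iodomethane (MeI), CI
Why: In this Williamson ether synthesis (SN2 of the phenoxides on MeI), excess reagent in a polar aprotic solvent also alkylates the hydrogen-bonded 2-OH, and the methyl ester is inert.

Step 4
Reactants: 7 methyl 2,4-dimethoxy-6-propylbenzoate
Product: 8 2,4-dimethoxy-6-propylbenzoic acid
Conditions: KOH (10 equiv), DMSO/H2O 4:1, 100 °C, 16 h; then 2 M HCl, 0 °C
Reagents that add atoms: potassium hydroxide, [K+].[OH-]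
Why: Saponification of this di-ortho-substituted benzoate needs poorly solvated hydroxide in hot aqueous DMSO, the aryl methyl ethers are inert to base, and cold acidification avoids protodecarboxylation of the electron-rich acid.

Step 5 (other half of 6)
Reactants: 6 methyl 2,4-dihydroxy-6-propylbenzoate
Product: 9 2,4-dihydroxy-6-propylbenzoic acid (divarinic acid)
Conditions: 2.5 M aq. KOH (6 equiv), N2, reflux, 3 h; then 2 M HCl, 0 °C, pH 2; extract with EtOAc, evaporate below 30 °C
Reagents that add atoms: potassium hydroxide, [K+].[OH-]
Why: In this saponification the ester is cleaved while the product sits as its base-stable phenoxide–carboxylate salt, and the free resorcylic acid is liberated only in the cold, where decarboxylation is slow.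

Step 6
Reactants: 9 2,4-dihydroxy-6-propylbenzoic acid
Product: 10 benzyl 2,4-dihydroxy-6-propylbenzoate
Conditions: BnBr (1.05 equiv), KHCO3 (1.5 equiv), DMF, rt, 16 h
Reagents that add atoms: benzyl bromide, BrCc1ccccc1
Why: This SN2 O-alkylation is chemoselective for the carboxylate because KHCO3 deprotonates only the carboxylic acid and not the phenols, so both OH groups stay free.

Step 7
Reactants: 8 2,4-dimethoxy-6-propylbenzoic acid; 10 benzyl 2,4-dihydroxy-6-propylbenzoate
Product: 12 benzyl 4-[(2,4-dimethoxy-6-propylbenzoyl)oxy]-2-hydroxy-6-propylbenzoate, via mixed anhydride 11 (not isolated)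
Conditions: (CF3CO)2O (4 equiv), dry toluene, rt, 4 h; aq. NaHCO3 wash
Reagents that add atoms: none
Why: In this mixed-anhydride esterification, trifluoroacetic anhydride turns the hindered, electron-rich acid into the acylium-like donor 11, which acylates only the open 4-OH of 10 because the 2-OH is hydrogen-bonded to, and shielded by, the neighbouring ester carbonyl.

Step 8
Reactants: 12 benzyl 4-[(2,4-dimethoxy-6-propylbenzoyl)oxy]-2-hydroxy-6-propylbenzoate
Product: 13 4-[(2,4-dimethoxy-6-propylbenzoyl)oxy]-2-hydroxy-6-propylbenzoic acid (target)
Conditions: H2 (1 atm), 10% Pd/C, EtOAc, rt, 3 h; filter, evaporate below 35 °C, crystallise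
Reagents that add atoms: none
Why: Catalytic hydrogenolysis of the benzylic C–O bond frees the acid under neutral conditions at room temperature, so the depside ester, the aryl ethers and the decarboxylation-prone salicylic acid unit stay intact.

## Compound list
1 | (E)-hept-3-en-2-one | CCC/C=C/C(C)=O | starting material
2 | dimethyl malonate | COC(=O)CC(=O)OC | starting material
3 | dimethyl 2-(2-oxoheptan-4-yl)propanedioate (racemic Michael adduct, not isolated) | CCCC(CC(C)=O)C(C(=O)OC)C(=O)OC | intermediate
4 | methyl 2-hydroxy-4-oxo-6-propylcyclohex-2-ene-1-carboxylate (racemic, enol form of the 2,4-dione) | CCCC1CC(=O)C=C(O)C1C(=O)OC | intermediate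
5 | methyl 3-bromo-2-hydroxy-4-oxo-6-propylcyclohex-2-ene-1-carboxylate (racemic, not isolated) | CCCC1CC(=O)C(Br)=C(O)C1C(=O)OC | intermediate
6 | methyl 2,4-dihydroxy-6-propylbenzoate (methyl divarinate) | CCCc1cc(O)cc(O)c1C(=O)OC | intermediate
7 | methyl 2,4-dimethoxy-6-propylbenzoate | CCCc1cc(OC)cc(OC)c1C(=O)OC | intermediate
8 | 2,4-dimethoxy-6-propylbenzoic acid | CCCc1cc(OC)cc(OC)c1C(=O)O | intermediate
9 | 2,4-dihydroxy-6-propylbenzoic acid (divarinic acid) | CCCc1cc(O)cc(O)c1C(=O)O | intermediate
10 | benzyl 2,4-dihydroxy-6-propylbenzoate | CCCc1cc(O)cc(O)c1C(=O)OCc1ccccc1 | intermediate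
11 | 2,4-dimethoxy-6-propylbenzoic trifluoroacetic anhydride (not isolated) | CCCc1cc(OC)cc(OC)c1C(=O)OC(=O)C(F)(F)F | intermediate
12 | benzyl 4-[(2,4-dimethoxy-6-propylbenzoyl)oxy]-2-hydroxy-6-propylbenzoate | CCCc1cc(OC(=O)c2c(CCC)cc(OC)cc2OC)cc(O)c1C(=O)OCc1ccccc1 | intermediate
13 | 4-[(2,4-dimethoxy-6-propylbenzoyl)oxy]-2-hydroxy-6-propylbenzoic acid (achiral) | CCCc1cc(OC(=O)c2c(CCC)cc(OC)cc2OC)cc(O)c1C(=O)O | target

## Summary
Total step count: 8.
Longest linear sequence: 6 steps (1, 2, 3, 4, 7, 8, or equally 1, 2, 5, 6, 7, 8).

Three steps most likely to fail: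

**Step 2 (aromatisation).** The product resorcinol is very electron-rich, so nuclear over-bromination and some loss of the ester can lower the yield and complicate purification. The fallback sets out from 4 and uses over-bromination on purpose. Excess Br2 (3.1 equiv) in AcOH at rt aromatises and brominates both free ring positions, giving one crystalline product, methyl 3,5-dibromo-2,4-dihydroxy-6-propylbenzoate F1. Hydrogenolysis of both C–Br bonds (H2, 10% Pd/C, NaOAc, MeOH, rt) then comes back to the route at 6.

**Step 5 (saponification of the free resorcylate).** The deactivated phenoxide ester needs heat, and divarinic acid can decarboxylate to 5-propylresorcinol during hydrolysis or acidification. The fallback sets out from 6 and takes a protecting-group detour.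
- BnBr (2.5 equiv) and K2CO3 in DMF at 50 °C give methyl 2,4-bis(benzyloxy)-6-propylbenzoate F2.
- This non-phenolic ester is saponified as in step 4 (KOH, DMSO/H2O, 100 °C, cold HCl) to the robust 2,4-bis(benzyloxy)-6-propylbenzoic acid F3.
- Both benzyl ethers are removed by H2 over 10% Pd/C in EtOAc at rt, under neutral conditions.

This comes back to the route at 9, which is taken into step 6 without heating.

**Step 7 (depside coupling).** The di-ortho-substituted acid is hindered. Under the acidic anhydride conditions, trifluoroacetylation of the phenol or ring C-acylation may compete. The fallback sets out from 8 and replaces acid-promoted in situ activation by a two-stage, base-mediated acylation through an isolated acyl donor. Oxalyl chloride with catalytic DMF in CH2Cl2 (0 °C → rt) gives 2,4-dimethoxy-6-propylbenzoyl chloride F4, freed of volatiles. It is added to 10 and K2CO3 (1.1 equiv) in dry acetone at rt, where only the more acidic, non-chelated 4-OH is turned into a phenoxide and acylated. This comes back to the route at 12.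

## Further compounds
F1 | step 2 | methyl 3,5-dibromo-2,4-dihydroxy-6-propylbenzoate | CCCc1c(Br)c(O)c(Br)c(O)c1C(=O)OC
F2 | step 5 | methyl 2,4-bis(benzyloxy)-6-propylbenzoate | CCCc1cc(OCc2ccccc2)cc(OCc2ccccc2)c1C(=O)OC
F3 | step 5 | 2,4-bis(benzyloxy)-6-propylbenzoic acid | CCCc1cc(OCc2ccccc2)cc(OCc2ccccc2)c1C(=O)O
F4 | step 7 | 2,4-dimethoxy-6-propylbenzoyl chloride | CCCc1cc(OC)cc(OC)c1C(=O)Cl
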